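(Readings and results stem from a simulated flask for an exercise, and the scatter is random.)

A chemist following the noon flask has a flat line and one earlier flat line from the autumn run, and must say what each means for the flask at the asked time.

| flask | starting complex | incoming ligand | remark | time |
|---|---|---|---|---|
| noon | 0.15 M | 0.18 M | the very flask that is asked about, followed so far |  |
| autumn | 0.30 M | 0.18 M | run made earlier |  |
| flask | 0.15 M | 0.180 M |  | 15 h |

- noon (time / h: complex with two exchanged / %): 2.50: 30.1; 5.00: 30.1; 8.00: 29.7; 10.0: 30.2; 12.0: 29.8
- autumn (time / min: complex with two exchanged / %): 15.0: 7.9; 30.0: 7.6; 40.0: 7.9; 60.0: 8.0; 80.0: 8.1

(standard deviation of a reading: 0.3 percentage points)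

- ash: at 15 h add starting complex, 50.0% of the amount charged, then wait 5.0 h
- larch: at 15 h take out 90% of the complex with two exchanged then present, then wait 5.0 h
- birch: at 15 h add incoming ligand, 100% of the amount charged, then wait 5.0 h
- elm: change nothing and wait 5.0 h more

- complex with two exchanged, in percent of the starting complex first charged, at 15 h
- the remedy with the largest gain of complex with two exchanged, or "none" below 2 percentage points (ash / larch / birch / elm / none)
- complex with two exchanged present, with what was taken out counted in, in percent of the starting complex first charged, after ash
- complex with two exchanged present, with what was taken out counted in, in percent of the starting complex first charged, after elm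

- complex with two exchanged that was removed still counts
- additions bring no volume worth counting

Each exchange costs one incoming ligand, so the charged ratio of incoming ligand to starting complex, 1.20 here, brackets the yield if all of that ligand reacts. The ceiling, with two ligands on each complex, is 60.0%. The floor, with every first exchange finished before any second begins, is 20.0%. For autumn the ceiling is 30.0% and the floor is nothing.

The noon readings average 30.0% and the autumn readings 7.90%. These place noon at 0.250 and autumn at 0.263 of the way from floor to ceiling, a fraction called the bracket share.

Two charges sharing nearly one bracket share suggest, in my own reckoning, a stall at the end of the ligand budget. Added starting complex brings no incoming ligand and birch does, so my reckoning keeps ash at the reading, 30.0%, and names birch as the remedy.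

The forecast gives 30%, inside the bracket, with birch as the remedy and 30% after elm, but 21% after ash, 9 percentage points below my figure, holding that “each plateau looks like equilibrium, not a stall”.

The flask gives 29.9%, 29.9% after ash, 29.9% after elm, and birch as best, with a gain of 19 points.

    complex with one exchanged + incoming ligand ⇌ leaving ligand + complex with two exchanged (K = 0.500, k = 0.570 M⁻¹ min⁻¹)
    complex with two exchanged + incoming ligand → over-reaction product (k = 0.160 M⁻¹ min⁻¹)
    leaving ligand → by-product carried off (k = 1.10 min⁻¹)
    starting complex + incoming ligand ⇌ leaving ligand + complex with one exchanged (K = 40.0, k = 1.20 M⁻¹ min⁻¹)

Incoming ligand, the limiting reagent, stands at 0% of its charge at 15.0 h, and the starting complex added in ash leaves this flask at 29.9%. Part of the gain by birch in this flask comes from the turning of leaving ligand into by-product carried off: with that step taken away, birch brings 1.7 points instead of 19 points. The bracket share of this flask comes out at 0.247. On the neighbour charged with 0.26 M of starting complex, with a ceiling of 34.6%, the noon share gives 8.64%, where that neighbour gives 10.6%.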